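**Retrosynthetic overview**

1. Numbering used below: carbocycle C1–C10 (C1 = furanone C=O, C2 = furanone CH, C3 = furanone O-bearing carbon, C4 carries the C15 methylene, C5 carries OH, C6 the lactone oxygen, C7 the lactone carbon chain C11(=C13)–C12, C8 the isovalerate, C10 carries the C14 methyl and the ether oxygen). The furanone ring (O, C3, C2, C1, C10) is the dehydrated hemiketal of a 10-hydroxy-1,3-diketone in which C2 lies between the C1 and C3 carbonyls. Putting sulfur between C1 and C2 turns it into an S-(2-oxoalkyl) thioester, the retron of a sulfide contraction.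
2. Key disconnection C1–C2: sulfur extrusion from an 11-membered thiolactone C1(=O)–S–C2 contracts it to the 10-membered carbocycle, and the C10 hydroxyl then closes the furanone onto C3 in the same flask. The thiolactone comes from a C1 thioacid and a C2 bromoketone by S-alkylation.
3. Further disconnections: C4–C5 (Morita–Baylis–Hillman reaction with methyl vinyl ketone, sets C5), C7–C8 (acyl radical addition to a butenolide, sets C7), C8–O (CBS reduction), C11–C13 (formaldehyde aldol on the butenolide; C13 is carried as CH2O-silyl and turned into the methylene last).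
4. Chiral pool: C10 from (S)-citramalic acid, C6 from (5S)-5-(hydroxymethyl)furan-2(5H)-one.
5. Ring order: γ-lactone (pool) → temporary 11-membered thiolactone → 10-membered carbocycle and furanone (key step) → C11=C13 methylene.

Key step: step 17

Remarks on the chemistry: both pool compounds are taken as commercial. The C11 configuration of the saturated lactone intermediates is destroyed in the last step; one C11 epimer (side chain trans to the C7 substituent) is drawn, and an epimer mixture would serve equally.

**Route**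

Step 1
Reactants: 1 (S)-citramalic acid
Product: 2 2-[(4S)-2,2,4-trimethyl-5-oxo-1,3-dioxolan-4-yl]acetic acid
Conditions: 2,2-dimethoxypropane, TsOH·H2O (cat.), rt
Reagents that add atoms: 2,2-dimethoxypropane (COC(C)(C)OC)
Why: Acid-catalysed transketalisation closes the five-membered dioxolanone on the α-hydroxy acid, protecting C10–OH and the C1 carboxyl while leaving the C8 carboxyl free; C10 is not touched.

Step 2
Reactants: 2 dioxolanone acid
Product: 3 (5S)-5-(2-hydroxyethyl)-2,2,5-trimethyl-1,3-dioxolan-4-one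
Conditions: BH3·SMe2, THF, 0 °C to rt; MeOH quench
Reagents that add atoms: none
Why: Borane reduces the free carboxylic acid chemoselectively in the presence of the ester-type dioxolanone carbonyl.

Step 3
Reactants: 3 dioxolanone alcohol
Product: 4 2-[(4S)-2,2,4-trimethyl-5-oxo-1,3-dioxolan-4-yl]acetaldehyde
Conditions: Dess–Martin periodinane, CH2Cl2, 0 °C to rt
Reagents that add atoms: none
Why: Dess–Martin oxidation under non-basic conditions should give the β-alkoxy aldehyde without β-elimination.

Step 4
Reactants: 5 (5S)-5-(hydroxymethyl)furan-2(5H)-one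
Product: 6 (5S)-5-[(tert-butyldimethylsilyloxy)methyl]furan-2(5H)-one
Conditions: TBSCl, imidazole, DMF, rt
Reagents that add atoms: tert-butyldimethylsilyl chloride (CC(C)(C)[Si](C)(C)Cl)
Why: Standard silylation of the primary alcohol (future C5).

Step 5
Reactants: 6 silyl butenolide
Product: 8 (5S)-5-[(tert-butyldimethylsilyloxy)methyl]-3-(hydroxymethyl)furan-2(5H)-one, via hydroxymethyl selenide 7 (not isolated)
Conditions: PhSeLi (from PhSeH, n-BuLi), THF, −78 °C; CH2O (gas); AcOH; then aq. H2O2, CH2Cl2, 0 °C to rt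
Reagents that add atoms: formaldehyde (C=O)
Why: Selenolate conjugate addition, aldol trapping of the lactone enolate by formaldehyde and selenoxide syn-elimination (a formal Morita–Baylis–Hillman hydroxymethylation) should return the butenolide with C13 on C11; the C6 stereocentre is not involved.

Step 6
Reactants: 8 hydroxymethyl butenolide
Product: 9 (5S)-5-[(tert-butyldimethylsilyloxy)methyl]-3-[(tert-butyldiphenylsilyloxy)methyl]furan-2(5H)-one
Conditions: TBDPSCl, imidazole, DMF, rt
Reagents that add atoms: tert-butyldiphenylsilyl chloride (CC(C)(C)[Si](Cl)(c1ccccc1)c1ccccc1)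
Why: Silylation with the more robust silyl group allows the C5 oxygen to be freed later without touching C13–O.

Step 7
Reactants: 4 dioxolanone aldehyde; 9 bis-silyl butenolide
Product: 10 (3R,4S,5S)-5-[(tert-butyldimethylsilyloxy)methyl]-3-[(tert-butyldiphenylsilyloxy)methyl]-4-{2-[(4S)-2,2,4-trimethyl-5-oxo-1,3-dioxolan-4-yl]acetyl}oxolan-2-one
Conditions: (n-Bu4N)4[W10O32] (2 mol %), aldehyde in slight excess, MeCN, 390 nm LED, rt
Reagents that add atoms: none
Why: Decatungstate hydrogen-atom-transfer photocatalysis converts the aldehyde into a nucleophilic acyl radical that adds to C7 of the butenolide anti to the C6 substituent (Giese-type hydroacylation), which sets C7 and the trans lactone; the C11 centre formed by back hydrogen transfer is of no consequence.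

Step 8
Reactants: 10 β-acyl lactone
Product: 11 secondary alcohol with an (R)-configured carbinol at C8
Conditions: (S)-2-methyl-CBS-oxazaborolidine (0.2 equiv), BH3·SMe2, THF, −30 °C; MeOH quench
Reagents that add atoms: none
Why: Corey–Bakshi–Shibata reduction, with the branched C7 residue as the large group and the C9 methylene as the small one, should set C8 (R) under reagent control.

Step 9
Reactants: 11 secondary alcohol (crude, used at once)
Product: 12 isovalerate of the C8 alcohol
Conditions: isovaleric anhydride, Et3N, DMAP (cat.), CH2Cl2, 0 °C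
Reagents that add atoms: 3-methylbutanoic anhydride (CC(C)CC(=O)OC(=O)CC(C)C)
Why: DMAP-catalysed acylation installs the target ester and is run immediately so that it outruns lactonisation of the γ-hydroxy dioxolanone.

Step 10
Reactants: 12 isovalerate
Product: 13 hydroxy acid with free C1 carboxyl, C10–OH and primary C5–OH
Conditions: 1 M aq. HCl, THF, rt
Reagents that add atoms: none
Why: Aqueous acid hydrolyses the acetonide-type dioxolanone and the primary TBS ether, while the TBDPS ether, the γ-lactone and the isovalerate should survive.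

Step 11
Reactants: 13 hydroxy acid
Product: 14 S-trityl thioester with free primary C5–OH
Conditions: Ph3CSH, EDC·HCl, HOAt, iPr2NEt, CH2Cl2, 0 °C to rt
Reagents that add atoms: triphenylmethanethiol (SC(c1ccccc1)(c1ccccc1)c1ccccc1)
Why: Carbodiimide thioesterification through the HOAt active ester, which the thiolate should capture much faster than the primary or tertiary hydroxyl groups.

Step 12
Reactants: 14 thioester alcohol
Product: 15 C5 aldehyde
Conditions: Dess–Martin periodinane, CH2Cl2, 0 °C to rt
Reagents that add atoms: none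
Why: Dess–Martin oxidation of the primary alcohol; the tertiary alcohol and the thioester are inert.

Step 13
Reactants: 15 aldehyde; 16 methyl vinyl ketone
Product: 17 Morita–Baylis–Hillman adduct with (5R)-hydroxyl, C4=C15 methylene and C3 methyl ketone
Conditions: DABCO (0.3 equiv), methyl vinyl ketone in excess, THF, 0 °C to rt
Reagents that add atoms: none
Why: Morita–Baylis–Hillman reaction, a pure addition of the enone α-carbon to the aldehyde; the amine–enone zwitterion should add in the polar Felkin–Anh sense (anti to the C6–O bond), which sets C5 (R) anti to O6 and forms C4–C5 with the enone already in place.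

Step 14
Reactants: 17 allylic alcohol
Product: 18 C5 TBS ether
Conditions: TBSOTf, 2,6-lutidine, CH2Cl2, −78 °C
Reagents that add atoms: tert-butyldimethylsilyl triflate (CC(C)(C)[Si](C)(C)OS(=O)(=O)C(F)(F)F)
Why: Low-temperature silyl triflate protection selects the secondary hydroxyl over the hindered tertiary C10 hydroxyl, which is deactivated by the adjacent acyl group.

Step 15
Reactants: 18 methyl ketone
Product: 20 C2 bromoketone carrying a C10 trimethylsilyl ether, via bis-silyl dienol ether 19 (not isolated)
Conditions: TMSOTf, Et3N, CH2Cl2, −20 °C; then NBS, THF, −78 °C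
Reagents that add atoms: N-bromosuccinimide (O=C1CCC(=O)N1Br); trimethylsilyl triflate (C[Si](C)(C)OS(=O)(=O)C(F)(F)F)
Why: Enol silylation can occur only toward C2 because C4 is sp2, and NBS brominates the resulting 2-silyloxydiene at the enol ether terminus (α-bromination of a silyl enol ether).

Step 16
Reactants: 20 bromoketone
Product: 22 eleven-membered thiolactone C1(=O)–S–C2 with free C10–OH, via thioacid 21 (not isolated)
Conditions: TFA, Et3SiH, CH2Cl2, 0 °C; evaporate; then slow addition to iPr2NEt, MeCN (1 mM), rt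
Reagents that add atoms: none
Why: Acidolysis of the trityl thioester with silane capture of the trityl cation frees the thioacid (and the C10 hydroxyl), and its thiocarboxylate displaces the α-bromoketone bromide in an SN2 macrocyclisation under high dilution.

Step 17
Reactants: 22 thiolactone
Product: 24 tricyclic furanone with C5–OTBS and C13–OTBDPS, via ten-membered hydroxy diketone 23 (not isolated)
Conditions: PPh3, LiBr, iPr2NEt, MeCN, 60 °C; then TsOH·H2O, rt
Reagents that add atoms: none
Why: Lithium-assisted enolisation at C2 (the only CH2 flanked by the C3 ketone and the acylthio group) is followed by 3-exo-trig attack of C2 on the thioester carbonyl C1 to give an oxido-thiirane, from which PPh3 abstracts sulfur to leave the enolate of the ten-membered 10-hydroxy-1,3-diketone, so that the C1–C2 bond is made by contraction of the eleven-membered thiolactone; this is the Eschenmoser sulfide contraction in its thioester (alkylative coupling) form, a reaction type that has been used to contract macrocyclic thia-lactones to β-dicarbonyl rings. On acidification the C10 hydroxyl adds across the ring to the C3 carbonyl (5-exo-trig hemiketalisation) and water is lost toward C2, which closes the 3(2H)-furanone. No stereocentre is created; C10 is quaternary and cannot epimerise, and because C4 is sp2 neither α'-enolisation nor β-elimination of the C5 silyloxy group can compete. Chemoselectivity rests on three things: C2–H is far more acidic than the lactone and ester α-hydrogens under LiBr/iPr2NEt, sulfur transfer to phosphorus is irreversible and so drains any reversible phosphine or thiolate addition to the C4=C15 enone, and the silyl ether on O5 leaves O10 as the only hydroxyl able to cyclise.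

Step 18
Reactants: 24 bis-silyl furanone
Product: 25 diol (free C5–OH and C13–OH)
Conditions: HF·pyridine, THF, 0 °C to rt
Reagents that add atoms: none
Why: Fluoride-mediated cleavage of both silyl ethers under mildly acidic conditions that the furanone, lactone and isovalerate should tolerate.

Step 19
Reactants: 25 diol
Product: 27 target CNP0409337.1, via primary mesylate 26 (not isolated)
Conditions: MsCl (1.1 equiv), Et3N, CH2Cl2, −20 °C; then DBU, 0 °C
Reagents that add atoms: none
Why: Chemoselective mesylation of the primary hydroxyl (the C5 hydroxyl is secondary, allylic and hindered) followed by E1cB elimination gives the α-methylene lactone and removes the C11 stereocentre.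

**Compound list**

1 | (S)-citramalic acid, (2S)-2-hydroxy-2-methylbutanedioic acid | OC(=O)C[C@](C)(O)C(=O)O | starting material
2 | 2-[(4S)-2,2,4-trimethyl-5-oxo-1,3-dioxolan-4-yl]acetic acid | OC(=O)C[C@]1(C)OC(C)(C)OC1=O | intermediate
3 | (5S)-5-(2-hydroxyethyl)-2,2,5-trimethyl-1,3-dioxolan-4-one | OCC[C@]1(C)OC(C)(C)OC1=O | intermediate
4 | 2-[(4S)-2,2,4-trimethyl-5-oxo-1,3-dioxolan-4-yl]acetaldehyde | O=CC[C@]1(C)OC(C)(C)OC1=O | intermediate
5 | (5S)-5-(hydroxymethyl)furan-2(5H)-one | O=C1O[C@H](CO)C=C1 | starting material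
6 | (5S)-5-[(tert-butyldimethylsilyloxy)methyl]furan-2(5H)-one | O=C1O[C@H](CO[Si](C)(C)C(C)(C)C)C=C1 | intermediate
7 | (5R)-5-[(tert-butyldimethylsilyloxy)methyl]-3-(hydroxymethyl)-4-(phenylselanyl)oxolan-2-one, SePh trans to both neighbouring substituents | O=C1O[C@H](CO[Si](C)(C)C(C)(C)C)[C@@H]([Se]c2ccccc2)[C@@H]1CO | intermediate
8 | (5S)-5-[(tert-butyldimethylsilyloxy)methyl]-3-(hydroxymethyl)furan-2(5H)-one | O=C1O[C@H](CO[Si](C)(C)C(C)(C)C)C=C1CO | intermediate
9 | (5S)-5-[(tert-butyldimethylsilyloxy)methyl]-3-[(tert-butyldiphenylsilyloxy)methyl]furan-2(5H)-one | O=C1O[C@H](CO[Si](C)(C)C(C)(C)C)C=C1CO[Si](c2ccccc2)(c2ccccc2)C(C)(C)C | intermediate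
10 | (3R,4S,5S)-5-[(TBSO)methyl]-3-[(TBDPSO)methyl]-4-{2-[(4S)-2,2,4-trimethyl-5-oxo-1,3-dioxolan-4-yl]acetyl}oxolan-2-one (C8 ketone, trans lactone) | O=C1O[C@H](CO[Si](C)(C)C(C)(C)C)[C@@H](C(=O)C[C@]2(C)OC(C)(C)OC2=O)[C@@H]1CO[Si](c3ccccc3)(c3ccccc3)C(C)(C)C | intermediate
11 | C8 alcohol: the side-chain ketone reduced to (R)-CH(OH); C6, C7, C10 as in the target | O=C1O[C@H](CO[Si](C)(C)C(C)(C)C)[C@@H]([C@H](O)C[C@]2(C)OC(C)(C)OC2=O)[C@@H]1CO[Si](c3ccccc3)(c3ccccc3)C(C)(C)C | intermediate
12 | C8 isovalerate (3-methylbutanoate) of the C8 alcohol | O=C1O[C@H](CO[Si](C)(C)C(C)(C)C)[C@@H]([C@H](OC(=O)CC(C)C)C[C@]2(C)OC(C)(C)OC2=O)[C@@H]1CO[Si](c3ccccc3)(c3ccccc3)C(C)(C)C | intermediate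
13 | hydroxy acid: lactone with CH2OH on C6, CH2OTBDPS on C11, and on C7 the chain (R)-CH(O-isovaleryl)–CH2–(S)-C(CH3)(OH)–CO2H | O=C1O[C@H](CO)[C@@H]([C@H](OC(=O)CC(C)C)C[C@](C)(O)C(=O)O)[C@@H]1CO[Si](c2ccccc2)(c2ccccc2)C(C)(C)C | intermediate
14 | S-(triphenylmethyl) thioester of the hydroxy acid (C1), primary C5–OH free | O=C1O[C@H](CO)[C@@H]([C@H](OC(=O)CC(C)C)C[C@](C)(O)C(=O)SC(c2ccccc2)(c2ccccc2)c2ccccc2)[C@@H]1CO[Si](c2ccccc2)(c2ccccc2)C(C)(C)C | intermediate
15 | C5 aldehyde of the S-trityl thioester | O=C1O[C@H](C=O)[C@@H]([C@H](OC(=O)CC(C)C)C[C@](C)(O)C(=O)SC(c2ccccc2)(c2ccccc2)c2ccccc2)[C@@H]1CO[Si](c2ccccc2)(c2ccccc2)C(C)(C)C | intermediate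
16 | methyl vinyl ketone (but-3-en-2-one) | CC(=O)C=C | starting material
17 | Morita–Baylis–Hillman adduct: C6 bears (R)-CH(OH)–C(=CH2)–C(=O)CH3 | O=C1O[C@H]([C@H](O)C(=C)C(C)=O)[C@@H]([C@H](OC(=O)CC(C)C)C[C@](C)(O)C(=O)SC(c2ccccc2)(c2ccccc2)c2ccccc2)[C@@H]1CO[Si](c2ccccc2)(c2ccccc2)C(C)(C)C | intermediate
18 | C5 tert-butyldimethylsilyl ether of the Morita–Baylis–Hillman adduct | O=C1O[C@H]([C@H](O[Si](C)(C)C(C)(C)C)C(=C)C(C)=O)[C@@H]([C@H](OC(=O)CC(C)C)C[C@](C)(O)C(=O)SC(c2ccccc2)(c2ccccc2)c2ccccc2)[C@@H]1CO[Si](c2ccccc2)(c2ccccc2)C(C)(C)C | intermediate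
19 | bis(trimethylsilyl) derivative of the methyl ketone: C2=C3(OTMS)–C4=C15 dienol ether and C10–OTMS | O=C1O[C@H]([C@H](O[Si](C)(C)C(C)(C)C)C(=C)C(=C)O[Si](C)(C)C)[C@@H]([C@H](OC(=O)CC(C)C)C[C@](C)(O[Si](C)(C)C)C(=O)SC(c2ccccc2)(c2ccccc2)c2ccccc2)[C@@H]1CO[Si](c2ccccc2)(c2ccccc2)C(C)(C)C | intermediate
20 | C2 bromoketone (BrCH2–C(=O)–C(=CH2)–) with C10–OTMS and S-trityl thioester | O=C1O[C@H]([C@H](O[Si](C)(C)C(C)(C)C)C(=C)C(=O)CBr)[C@@H]([C@H](OC(=O)CC(C)C)C[C@](C)(O[Si](C)(C)C)C(=O)SC(c2ccccc2)(c2ccccc2)c2ccccc2)[C@@H]1CO[Si](c2ccccc2)(c2ccccc2)C(C)(C)C | intermediate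
21 | bromoketone thioacid (C1 thiocarboxylic S-acid, C10–OH free) | O=C1O[C@H]([C@H](O[Si](C)(C)C(C)(C)C)C(=C)C(=O)CBr)[C@@H]([C@H](OC(=O)CC(C)C)C[C@](C)(O)C(=O)S)[C@@H]1CO[Si](c2ccccc2)(c2ccccc2)C(C)(C)C | intermediate
22 | eleven-membered thiolactone fused to the γ-lactone (ring: C1(=O), S, C2, C3(=O), C4(=CH2), C5–C10); stereocentres as in the target, C11 side chain trans to C8 | CC(C)(C)[Si](c1ccccc1)(c1ccccc1)OC[C@@H]1C(=O)O[C@H]2[C@H]1[C@H](OC(=O)CC(C)C)C[C@](C)(O)C(=O)SCC(=O)C(=C)[C@H]2O[Si](C)(C)C(C)(C)C | intermediate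
23 | ten-membered 10-hydroxy-1,3-diketone (C1 and C3 ketones, C2 methylene) fused to the γ-lactone | CC(C)(C)[Si](c1ccccc1)(c1ccccc1)OC[C@@H]1C(=O)O[C@H]2[C@H]1[C@H](OC(=O)CC(C)C)C[C@](C)(O)C(=O)CC(=O)C(=C)[C@H]2O[Si](C)(C)C(C)(C)C | intermediate
24 | tricyclic furanone: target skeleton with C5–OTBS and saturated C11 bearing CH2OTBDPS | CC(C)(C)[Si](c1ccccc1)(c1ccccc1)OC[C@@H]1C(=O)O[C@H]2[C@H]1[C@H](OC(=O)CC(C)C)C[C@]1(C)OC(=CC1=O)C(=C)[C@H]2O[Si](C)(C)C(C)(C)C | intermediate
25 | diol: target skeleton with C5–OH and C11–CH2OH | OC[C@@H]1C(=O)O[C@H]2[C@H]1[C@H](OC(=O)CC(C)C)C[C@]1(C)OC(=CC1=O)C(=C)[C@H]2O | intermediate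
26 | C13 methanesulfonate of the diol | CS(=O)(=O)OC[C@@H]1C(=O)O[C@H]2[C@H]1[C@H](OC(=O)CC(C)C)C[C@]1(C)OC(=CC1=O)C(=C)[C@H]2O | intermediate
27 | CNP0409337.1 | C=C1C(=O)O[C@H]2[C@H]1[C@H](OC(=O)CC(C)C)C[C@]1(C)OC(=CC1=O)C(=C)[C@H]2O | target

**Summary**

Total step count: 19. Longest linear sequence: 16 steps (steps 4–6 or steps 1–3, then steps 7–19).

Steps most likely to fail:

1. Step 17. Sulfur extrusion may stall: the oxido-thiirane can revert, the sulfur-bound enolate or the phosphine can add to the C4=C15 enone, and transannular strain can slow the 3-exo attack, so that oligomerisation overtakes contraction. The fallback closes the same bond without sulfur by a Dieckmann-type acylation. It sets out from 18, whose C10 hydroxyl is capped (TMSCl, imidazole) to give the trimethylsilyl ether F1. Slow addition of F1 to LiN(SiMe3)2 (2.2 equiv, THF, −78 to 0 °C, high dilution) forms the C2 enolate, the only enolisable ketone position, which is acylated by the S-trityl thioester with loss of triphenylmethanethiolate to give the ten-membered diketone silyl ether F2. TsOH·H2O in CH2Cl2 then removes the trimethylsilyl group and cyclodehydrates to 24, where the route is rejoined (steps 15 and 16 are not needed).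

2. Step 7. Addition of the acyl radical to the α-substituted butenolide may be too slow, so that decarbonylation, hydrogen abstraction from the silyl ether methylenes and back hydrogen transfer to the acyl radical take over. The fallback generates the radical in a chain process from a selenoester instead of by photocatalytic hydrogen abstraction. It sets out from acid 2, which is converted (PhSeSePh, PBu3, CH2Cl2) into the Se-phenyl selenoester F3. Heating F3 with 9, (Me3Si)3SiH and AIBN in benzene at 80 °C gives 10, where the route is rejoined (steps 2 and 3 are not needed).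

3. Step 13. Turnover of the amine-catalysed addition may be slow, so that methyl vinyl ketone oligomerises and the α-oxy aldehyde hydrates or epimerises at C6 before it is captured; facial selectivity may also be modest. The fallback is a Nozaki–Hiyama–Kishi coupling. It sets out from 15, which is coupled with 2-(1-bromoethenyl)-2-methyl-1,3-dioxolane (CrCl2, NiCl2 cat., DMF, rt); the alkenylchromium reagent should add in the Felkin sense to give the ketal alcohol F4. PPTS in wet acetone then frees the ketone and gives 17, where the route is rejoined.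

Further compounds
F1 | step 17 | C10 trimethylsilyl ether of 18 | O=C1O[C@H]([C@H](O[Si](C)(C)C(C)(C)C)C(=C)C(C)=O)[C@@H]([C@H](OC(=O)CC(C)C)C[C@](C)(O[Si](C)(C)C)C(=O)SC(c2ccccc2)(c2ccccc2)c2ccccc2)[C@@H]1CO[Si](c2ccccc2)(c2ccccc2)C(C)(C)C
F2 | step 17 | ten-membered 1,3-diketone with C10–OTMS, C5–OTBS and C13–OTBDPS | CC(C)(C)[Si](c1ccccc1)(c1ccccc1)OC[C@@H]1C(=O)O[C@H]2[C@H]1[C@H](OC(=O)CC(C)C)C[C@](C)(O[Si](C)(C)C)C(=O)CC(=O)C(=C)[C@H]2O[Si](C)(C)C(C)(C)C
F3 | step 7 | Se-phenyl 2-[(4S)-2,2,4-trimethyl-5-oxo-1,3-dioxolan-4-yl]ethaneselenoate | O=C([Se]c1ccccc1)C[C@]1(C)OC(C)(C)OC1=O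
F4 | step 13 | ketal alcohol: C6 bears (R)-CH(OH)–C(=CH2)–C(CH3)(OCH2CH2O) | O=C1O[C@H]([C@H](O)C(=C)C2(C)OCCO2)[C@@H]([C@H](OC(=O)CC(C)C)C[C@](C)(O)C(=O)SC(c3ccccc3)(c3ccccc3)c3ccccc3)[C@@H]1CO[Si](c3ccccc3)(c3ccccc3)C(C)(C)C
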